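**Retrosynthetic overview**
1. The target is the 1,3-syn (3R,5S) diacetate; it comes from the syn-diol by O-acetylation, with the aryl acetates removed again in the same flask. No ring is formed anywhere; both arenes arrive with the starting materials.
2. The syn-diol comes from an (E)-hept-4-en-3-one: the C5–O bond is made by enantioselective conjugate hydroperoxidation, and the peroxide then builds the boron chelate that steers hydride to C3 (1,3-syn).
3. The enone comes from zingerone and 3-(4-hydroxy-3,5-dimethoxyphenyl)propanal by aldol condensation (C4–C5).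
4. The aldehyde comes from methoxyeugenol by anti-Markovnikov hydration and oxidation.

Assumption: the quinidine-derived amine 9-amino(9-deoxy)epiquinidine is taken to deliver the peroxide to the enone face that gives 5S; if the first run shows the opposite sense, the quinine-derived pseudoenantiomer is used with nothing else changed.

**Step 1**
Reactants: 1 4-allyl-2,6-dimethoxyphenol (methoxyeugenol)
Product: 3 4-(3-hydroxypropyl)-2,6-dimethoxyphenol, via bis-boryl adduct 2 (not isolated)
Conditions: 9-BBN (2.3 equiv), THF, 0 °C to rt; then 3 M NaOH, 30% H2O2, 0 °C to rt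
Reagents that add atoms: hydrogen peroxide OO (oxygen of the new OH); 9-BBN B1C2CCCC1CCC2 (boron in intermediate 2 only)
Why: Hydroboration–oxidation with 9-BBN puts boron on the terminal carbon (>99:1), the phenol only consumes one equivalent as an aryl borinate that is hydrolysed in the alkaline peroxide work-up, and no stereocenter is formed.

**Step 2**
Reactants: 3 4-(3-hydroxypropyl)-2,6-dimethoxyphenol
Product: 4 3-(4-hydroxy-3,5-dimethoxyphenyl)propanal
Conditions: SO3·pyridine (3 equiv), DMSO, Et3N, CH2Cl2, 0 °C
Reagents that add atoms: none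
Why: Parikh–Doering (activated-DMSO) oxidation stops at the aldehyde and, unlike hypervalent-iodine or Cr(VI) oxidants, is not expected to attack the electron-rich free phenol.

**Step 3**
Reactants: 4 3-(4-hydroxy-3,5-dimethoxyphenyl)propanal; 5 zingerone (4-(4-hydroxy-3-methoxyphenyl)butan-2-one)
Product: 7 (E)-1-(4-hydroxy-3-methoxyphenyl)-7-(4-hydroxy-3,5-dimethoxyphenyl)hept-4-en-3-one, via racemic aldol 6 (not isolated)
Conditions: pyrrolidine (0.5 equiv), AcOH (0.5 equiv), THF, rt to 40 °C; 5 in 2-fold excess, 4 added over 4 h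
Reagents that add atoms: none
Why: Amine-catalysed cross-aldol condensation: pyrrolidine forms the less substituted (methyl-side) enamine of 5, which adds to 4, and E1cB loss of water gives the conjugated E-enone (the same union that makes shogaol-type enones from zingerone); excess ketone and slow aldehyde addition suppress self-condensation of 4.

**Step 4**
Reactants: 7 (E)-1-(4-hydroxy-3-methoxyphenyl)-7-(4-hydroxy-3,5-dimethoxyphenyl)hept-4-en-3-one
Product: 11 (3R,5S)-1-(4-hydroxy-3-methoxyphenyl)-7-(4-hydroxy-3,5-dimethoxyphenyl)heptane-3,5-diol, via hydroperoxy ketone 8 (not isolated), via peroxyhemiketal 9 (not isolated), via diethylboron chelate 10 (not isolated)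
Conditions: 9-amino(9-deoxy)epiquinidine (10 mol%), Cl3CCO2H (20 mol%), 50% aq H2O2 (1.5 equiv), THF, 30 °C; then THF/MeOH 4:1, BEt3 (3 equiv), Ar, −78 to −40 °C; NaBH4 (3 equiv), −78 °C; AcOH, MeOH co-evaporation
Reagents that add atoms: hydrogen peroxide OO (the C5 oxygen); triethylborane CCB(CC)CC (boron in intermediate 10 only)
Why: Proposed new method: a peroxide-to-boron relay in which the O–O bond installed by the enantioselective oxa-Michael step is the internal oxidant that builds the Narasaka–Prasad chelate – the primary-amine salt forms the iminium ion of 7 and its quinuclidine guides H2O2 to one face of C5 (C5–O bond, 5S; closest known reaction: the cinchona-amine Weitz–Scheffer-type conjugate hydroperoxidation of acyclic enones), hydroperoxide 8 (resting as peroxyhemiketal 9) then binds BEt3 and a 1,2-ethyl shift from boron to oxygen cleaves the O–O bond (the elementary step of organoborane oxidation and of the Bu3B/air activation in the original Narasaka reduction) to give ethanol and the six-membered Et2B chelate 10, and external axial hydride attack of NaBH4 on this half-chair chelate sets C3 as R (1,3-syn); new are the use of a β-hydroperoxy ketone as oxidant and ligand source for the boron chelate and the direct enone-to-syn-1,3-diol conversion in one flask.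

**Step 5**
Reactants: 11 (3R,5S)-1-(4-hydroxy-3-methoxyphenyl)-7-(4-hydroxy-3,5-dimethoxyphenyl)heptane-3,5-diol
Product: 13 (3R,5S)-1-(4-hydroxy-3-methoxyphenyl)-7-(4-hydroxy-3,5-dimethoxyphenyl)heptane-3,5-diyl diacetate, via tetraacetate 12 (not isolated)
Conditions: Ac2O (6 equiv), pyridine, DMAP (5 mol%), CH2Cl2, rt; then pyrrolidine (8 equiv), 0 °C to rt, 1 h
Reagents that add atoms: acetic anhydride CC(=O)OC(C)=O
Why: Exhaustive DMAP-catalysed acetylation followed by chemoselective aminolysis: the two aryl acetates (phenoxide leaving groups) are cleaved by pyrrolidine within minutes while the secondary alkyl acetates are inert at rt, and with no free aliphatic OH left there is no acyl migration or change at C3 or C5.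

**Compound list**
1 | 4-allyl-2,6-dimethoxyphenol (methoxyeugenol) | C=CCc1cc(OC)c(O)c(OC)c1 | starting material
2 | 9-[3-(4-(9-borabicyclo[3.3.1]nonan-9-yloxy)-3,5-dimethoxyphenyl)propyl]-9-borabicyclo[3.3.1]nonane (bis-boryl adduct) | COc1cc(CCCB2C3CCCC2CCC3)cc(OC)c1OB1C2CCCC1CCC2 | intermediate
3 | 4-(3-hydroxypropyl)-2,6-dimethoxyphenol | OCCCc1cc(OC)c(O)c(OC)c1 | intermediate
4 | 3-(4-hydroxy-3,5-dimethoxyphenyl)propanal | O=CCCc1cc(OC)c(O)c(OC)c1 | intermediate
5 | zingerone, 4-(4-hydroxy-3-methoxyphenyl)butan-2-one | CC(=O)CCc1ccc(O)c(OC)c1 | starting material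
6 | rac-5-hydroxy-1-(4-hydroxy-3-methoxyphenyl)-7-(4-hydroxy-3,5-dimethoxyphenyl)heptan-3-one (racemic aldol) | COc1cc(CCC(=O)CC(O)CCc2cc(OC)c(O)c(OC)c2)ccc1O | intermediate
7 | (E)-1-(4-hydroxy-3-methoxyphenyl)-7-(4-hydroxy-3,5-dimethoxyphenyl)hept-4-en-3-one | COc1cc(CCC(=O)/C=C/CCc2cc(OC)c(O)c(OC)c2)ccc1O | intermediate
8 | (5S)-5-hydroperoxy-1-(4-hydroxy-3-methoxyphenyl)-7-(4-hydroxy-3,5-dimethoxyphenyl)heptan-3-one | COc1cc(CCC(=O)C[C@H](CCc2cc(OC)c(O)c(OC)c2)OO)ccc1O | intermediate
9 | (5S)-5-[2-(4-hydroxy-3,5-dimethoxyphenyl)ethyl]-3-[2-(4-hydroxy-3-methoxyphenyl)ethyl]-1,2-dioxolan-3-ol (peroxyhemiketal, both C3 epimers) | COc1cc(CCC2(O)C[C@H](CCc3cc(OC)c(O)c(OC)c3)OO2)ccc1O | intermediate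
10 | (5S)-5-[(diethylboranyl)oxy]-1-(4-hydroxy-3-methoxyphenyl)-7-(4-hydroxy-3,5-dimethoxyphenyl)heptan-3-one (B–O=C chelate) | COc1cc(CCC(=O)C[C@H](CCc2cc(OC)c(O)c(OC)c2)OB(CC)CC)ccc1O | intermediate
11 | (3R,5S)-1-(4-hydroxy-3-methoxyphenyl)-7-(4-hydroxy-3,5-dimethoxyphenyl)heptane-3,5-diol (syn) | COc1cc(CC[C@H](C[C@H](CCc2cc(OC)c(O)c(OC)c2)O)O)ccc1O | intermediate
12 | (3R,5S)-1-(4-acetoxy-3-methoxyphenyl)-7-(4-acetoxy-3,5-dimethoxyphenyl)heptane-3,5-diyl diacetate (tetraacetate) | COc1cc(CC[C@H](C[C@H](CCc2cc(OC)c(OC(C)=O)c(OC)c2)OC(C)=O)OC(C)=O)ccc1OC(C)=O | intermediate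
13 | (3R,5S)-1-(4-hydroxy-3-methoxyphenyl)-7-(4-hydroxy-3,5-dimethoxyphenyl)heptane-3,5-diyl diacetate | COc1cc(CC[C@H](C[C@H](CCc2cc(OC)c(O)c(OC)c2)OC(C)=O)OC(C)=O)ccc1O | target

**Step count and risks**
Total steps: 5. Longest linear sequence: 5 (1 → 3 → 4 → 7 → 11 → 13); zingerone 5 enters at step 3.

The three steps most likely to fail:

Step 4 (the proposed new step). With a ketone that carries a CH2 on the far side, the hydroperoxy-enamine may close to the epoxide instead of hydrolysing to 8/9. BEt3 may also cleave the O–O bond by a radical path without placing boron on the C5 oxygen, which would erode the syn selectivity. The fallback uses known chemistry only, sets out from 7 and comes back at 11. The same amine salt and H2O2 are run at 50 °C and finished with aqueous NaOH, which is the established asymmetric Weitz–Scheffer epoxidation of acyclic enones, to give (4R,5S)-4,5-epoxy-1-(4-hydroxy-3-methoxyphenyl)-7-(4-hydroxy-3,5-dimethoxyphenyl)heptan-3-one F3. Its Cα–O bond is opened with SmI2 (THF/MeOH, −90 °C) to give (5S)-5-hydroxy-1-(4-hydroxy-3-methoxyphenyl)-7-(4-hydroxy-3,5-dimethoxyphenyl)heptan-3-one F4. F4 is reduced under standard Narasaka–Prasad conditions (Et2BOMe, NaBH4, THF/MeOH, −78 °C) to 11.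

Step 3. The risks are self-condensation of the enolisable aldehyde 4, reaction at the C2 methylene side of 5, and reversible aza-Michael addition of pyrrolidine to 7. The fallback sets out from 4 and 5 and comes back at 7. Zingerone is converted into its lithium phenoxide/kinetic methyl enolate (LDA 2.1 equiv, THF, −78 °C) and treated with the lithium phenoxide of 4 (LiHMDS 1.0 equiv, −78 °C). This directed aldol addition gives racemic aldol 6, which is now isolated and dehydrated with catalytic TsOH in toluene at 60 °C (the gingerol-to-shogaol dehydration) to 7. This fallback makes no compound outside the list (F0).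

Step 2. The free syringyl phenol may be sulfated or oxidised, and 4 may self-condense under Et3N. The fallback sets out from 3 and comes back at 7. The phenol is acetylated selectively (Ac2O 1.05 equiv, 1 M aqueous NaOH, 0 °C; the phenoxide reacts, the primary alcohol does not) to give 4-(3-hydroxypropyl)-2,6-dimethoxyphenyl acetate F1. Dess–Martin periodinane (NaHCO3, CH2Cl2), now safe, gives 2,6-dimethoxy-4-(3-oxopropyl)phenyl acetate F2. F2 is used in step 3 in place of 4 with one extra equivalent of pyrrolidine, which removes the aryl acetate by aminolysis in the flask while the condensation with 5 delivers 7.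

**Further compounds**
F1 | step 2 | 4-(3-hydroxypropyl)-2,6-dimethoxyphenyl acetate | CC(=O)Oc1c(OC)cc(CCCO)cc1OC
F2 | step 2 | 2,6-dimethoxy-4-(3-oxopropyl)phenyl acetate | CC(=O)Oc1c(OC)cc(CCC=O)cc1OC
F0 | step 3 | none | none
F3 | step 4 | (4R,5S)-4,5-epoxy-1-(4-hydroxy-3-methoxyphenyl)-7-(4-hydroxy-3,5-dimethoxyphenyl)heptan-3-one | COc1cc(CCC(=O)[C@@H]2O[C@H]2CCc3cc(OC)c(O)c(OC)c3)ccc1O
F4 | step 4 | (5S)-5-hydroxy-1-(4-hydroxy-3-methoxyphenyl)-7-(4-hydroxy-3,5-dimethoxyphenyl)heptan-3-one | COc1cc(CCC(=O)C[C@H](CCc2cc(OC)c(O)c(OC)c2)O)ccc1O
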